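Retrosynthesis: the C19–O7 lactone, the C6–Cl bond and both acetates are cut last-formed-first; then C3=C4 (back to an eleven-membered C3–SO2–C4 sulfone), the two C–S bonds, C5–C6, C2–C3, the ring A bonds C1–C10 and C13–C14 ([4+2]), C10=C11 and C8–C17, which leaves L-arabinose (C6–C10).
Forward: the arabinose-derived 3-ulose receives C17–C19 at C8 as an isopropenyl group, whose methyl is then oxidised to C19–OH; a Wittig olefination and a Diels–Alder reaction build ring A (C1, C10–C14) on C10; C3 and then C4/C5/C16 are attached; Na2S closes the eleven-membered thiacycle; SO2 extrusion contracts it to the ten-membered carbocycle; the γ-lactone, the chloride and the free 12-OH come last.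
Enabling feature: in the ten-membered ring the Z-C3=C4 bond lies between the C2 carbinol and the exocyclic C5=C16 methylene, so C3 (terminus of a C2 chlorohydrin/epoxide) and C4 (allylic) are both readily alkylated by sulfur, and C4–H of the resulting sulfone is the one allylic, α-sulfonyl site for halogenation.
Stereochemistry: C7 and C9 come from L-arabinose; C8 from convex-face addition to the 3-ulose; C17 from hydrogenation with Ru(OAc)2(BINAP); C10 and C1 from the Diels–Alder step (face fixed by C9, formyl exo); C2 from CBS reduction; C11 from kinetic protonation; C12 from reduction then Mitsunobu inversion; C6 from Felkin–Anh reduction then SN2 chlorination.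

Key step: step 28

Numbering: briarane locants are used throughout (C1 quaternary with Me-15, C2, C3=C4, C5=C16, C6, C7, C8, C9, C10, C11 with Me-20, C12, C13=C14, C17 with Me-18, C19); ring A is C1, C10–C14; C1–C5 of L-arabinose become C6–C10.
Assumption: one enantiomer of the BINAP ligand in step 6 is taken to give the centre that becomes 17R; which one does so on this substrate is not assigned in advance.

Step 1
Reactants: 1 L-arabinose
Product: 2 5-O-(tert-butyldiphenylsilyl)-L-arabinofuranose (anomeric mixture)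
Conditions: TBDPSCl (1.05 equiv), imidazole, DMF, 0 °C to rt
Reagents that add atoms: tert-butyl(chloro)diphenylsilane, CC(C)(C)[Si](Cl)(c1ccccc1)c1ccccc1
Why: Silyl ether formation at the only primary hydroxyl, which exists in the furanose tautomers, drains the pyranose–furanose equilibrium to the 5-O-silyl furanose without touching a stereocentre.

Step 2
Reactants: 2 5-O-(tert-butyldiphenylsilyl)-L-arabinofuranose
Product: 3 5-O-TBDPS-1,2-O-isopropylidene-β-L-arabinofuranose
Conditions: 2,2-dimethoxypropane, acetone, CSA (cat.), 0 °C to rt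
Reagents that add atoms: 2,2-dimethoxypropane, COC(C)(C)OC
Why: Acid-catalysed acetonide formation takes the only cis-1,2-diol of the furanose (O1/O2 of the β-anomer), which fixes the anomeric centre and leaves 3-OH as the single free hydroxyl.

Step 3
Reactants: 3 5-O-TBDPS-1,2-O-isopropylidene-β-L-arabinofuranose
Product: 4 5-O-TBDPS-1,2-O-isopropylidene-β-L-threo-pentofuranos-3-ulose
Conditions: DMP (Dess–Martin periodinane), NaHCO3, CH2Cl2, rt
Reagents that add atoms: none
Why: Dess–Martin oxidation of the single secondary alcohol gives the C8 ketone under neutral conditions that do not epimerise the flanking C7 and C9 centres.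

Step 4
Reactants: 4 5-O-TBDPS-1,2-O-isopropylidene-β-L-threo-pentofuranos-3-ulose; 5 isopropenylmagnesium bromide
Product: 6 5-O-TBDPS-1,2-O-isopropylidene-3-C-(prop-1-en-2-yl)-β-L-lyxofuranose
Conditions: 5 (1.5 equiv), THF, −78 °C; then H2O
Reagents that add atoms: none
Why: Grignard 1,2-addition to the ketone occurs on the convex face anti to the 1,2-acetonide and the C10 arm, so C8 receives the C17–C19 unit exo and its tertiary hydroxyl cis to O7 (L-lyxo).

Step 5
Reactants: 6 5-O-TBDPS-1,2-O-isopropylidene-3-C-(prop-1-en-2-yl)-β-L-lyxofuranose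
Product: 7 5-O-TBDPS-3-C-(3-hydroxyprop-1-en-2-yl)-1,2-O-isopropylidene-β-L-lyxofuranose
Conditions: SeO2 (0.5 equiv), t-BuOOH (2 equiv), salicylic acid (0.1 equiv), CH2Cl2, 25 °C
Reagents that add atoms: tert-butyl hydroperoxide, CC(C)(C)OO
Why: Allylic oxidation with SeO2 (ene reaction, then [2,3]-sigmatropic shift of the allylseleninic acid, the selenium being reoxidised by the hydroperoxide) can take a hydrogen only from the methyl group, because the other allylic carbon is the quaternary C8, and so gives the 2-substituted allyl alcohol without touching a stereocentre.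

Step 6
Reactants: 7 5-O-TBDPS-3-C-(3-hydroxyprop-1-en-2-yl)-1,2-O-isopropylidene-β-L-lyxofuranose
Product: 8 5-O-TBDPS-3-C-[(2S)-1-hydroxypropan-2-yl]-1,2-O-isopropylidene-β-L-lyxofuranose
Conditions: H2 (50 atm), Ru(OAc)2(BINAP) (2 mol%, the enantiomer that delivers 8), MeOH, 25 °C
Reagents that add atoms: none
Why: Noyori asymmetric hydrogenation of an allylic alcohol, in which the primary hydroxyl binds ruthenium and the BINAP ligand rather than the locally near-symmetric furanose selects the C17 face, should set C17 (Me-18).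

Step 7
Reactants: 8 5-O-TBDPS-3-C-[(2S)-1-hydroxypropan-2-yl]-1,2-O-isopropylidene-β-L-lyxofuranose
Product: 9 5-O-TBDPS-3-C-[(2S)-1-(4-methoxybenzyloxy)propan-2-yl]-1,2-O-isopropylidene-β-L-lyxofuranose
Conditions: NaH (1.05 equiv), PMBCl, Bu4NI (cat.), DMF, 0 °C
Reagents that add atoms: 4-methoxybenzyl chloride, COc1ccc(CCl)cc1
Why: Williamson etherification of the primary alkoxide protects C19–OH, the tertiary 8-OH being too hindered to be alkylated by one equivalent of base.

Step 8
Reactants: 9 5-O-TBDPS-3-C-[(2S)-1-(4-methoxybenzyloxy)propan-2-yl]-1,2-O-isopropylidene-β-L-lyxofuranose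
Product: 10 3-C-[(2S)-1-(4-methoxybenzyloxy)propan-2-yl]-1,2-O-isopropylidene-β-L-lyxofuranose
Conditions: Bu4NF, THF, 0 °C
Reagents that add atoms: none
Why: Fluoride-induced cleavage of the silyl ether frees the C10 primary alcohol while PMB ether and acetonide are inert.

Step 9
Reactants: 10 3-C-[(2S)-1-(4-methoxybenzyloxy)propan-2-yl]-1,2-O-isopropylidene-β-L-lyxofuranose
Product: 11 3-C-[(2S)-1-(4-methoxybenzyloxy)propan-2-yl]-1,2-O-isopropylidene-β-L-lyxo-pentodialdo-1,4-furanose (C10 aldehyde)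
Conditions: DMP, NaHCO3, CH2Cl2, 0 °C to rt
Reagents that add atoms: none
Why: Dess–Martin oxidation of the primary alcohol gives the C10 aldehyde under buffered conditions that leave the tertiary alcohol and the α-alkoxy centre C9 untouched.

Step 10
Reactants: 11 C10 aldehyde; 12 3-(triphenyl-λ5-phosphanylidene)butan-2-one
Product: 13 (E)-enone C9–CH=C(CH3)–C(=O)CH3 on the furanose (C10=C11 with Me-20; C12 ketone; C13 methyl)
Conditions: toluene, 80 °C
Reagents that add atoms: none
Why: Wittig olefination with the stabilised α-methyl ylide forms C10=C11 as the (E)-trisubstituted enone without added base, so C9 is not epimerised.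

Step 11
Reactants: 13 (E)-enone
Product: 14 2-silyloxy diene C9–CH=C(CH3)–C(OSiEt3)=CH2 with 8-O-SiEt3
Conditions: Et3SiOTf (2.5 equiv), Et3N, CH2Cl2, −78 to 0 °C
Reagents that add atoms: triethylsilyl triflate, CC[Si](CC)(CC)OS(=O)(=O)C(F)(F)F
Why: Soft enolisation at the C13 methyl gives the cross-conjugated silyl dienol ether (silyl enol ether formation) and the tertiary 8-OH is silylated in the same operation.

Step 12
Reactants: 14 2-silyloxy diene; 15 methacrolein
Product: 16 Diels–Alder adduct: ring A with C1 (Me-15 and CHO) and C10 configured as in the target and a C11=C12 triethylsilyl enol ether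
Conditions: methacrolein (3 equiv), Me2AlCl (0.3 equiv), CH2Cl2, −78 to −40 °C
Reagents that add atoms: none
Why: Lewis-acid-catalysed Diels–Alder reaction forms C1–C10 and C13–C14: the C12 silyloxy group sends the nucleophilic terminus C13 to the β-carbon of methacrolein, the dienophile adds to the diene face anti to the quaternary C8 while H9 eclipses the diene to avoid 1,3-allylic strain with Me-20 (sets C10), and the formyl group goes exo, methyl endo, away from the bulky C9 substituent (sets C1 with Me-15 cis to C9).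

Step 13
Reactants: 16 Diels–Alder adduct; 17 chloroiodomethane
Product: 20 chloromethyl ketone (C2 ketone; C3–Cl), via chloromethyllithium 18 (not isolated), via chlorohydrin mixture 19 (not isolated)
Conditions: ICH2Cl, MeLi·LiBr, THF, −78 °C; AcOH at −78 °C; then DMP, NaHCO3, CH2Cl2, rt
Reagents that add atoms: none
Why: Iodine–lithium exchange generates chloromethyllithium, which adds to the neopentyl aldehyde (1,2-addition), and Dess–Martin oxidation merges the two C2 epimers into one α-chloro ketone so that C2 can be set by reagent control.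

Step 14
Reactants: 20 chloromethyl ketone
Product: 21 (2R)-chlorohydrin (C2–OH, C3–Cl)
Conditions: (R)-2-methyl-CBS-oxazaborolidine (20 mol%), catecholborane, toluene, −78 to −40 °C
Reagents that add atoms: none
Why: Corey–Bakshi–Shibata reduction, with the quaternary C1 as the large and CH2Cl as the small substituent, should deliver hydride to the face that gives the (2R)-chlorohydrin, which is the C2 configuration of the target.

Step 15
Reactants: 21 (2R)-chlorohydrin
Product: 22 ring A C12 ketone with Me-20 cis to C9 and free 2-OH and 8-OH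
Conditions: HF·pyridine, pyridine, THF, 0 °C
Reagents that add atoms: none
Why: Protodesilylation of the silyl enol ether puts the proton on C11 from the α face, anti to the pseudo-axial C10 substituent (1,2-allylic strain with Me-20), which sets C11 with Me-20 cis to C9, and the tertiary silyl ether is cleaved as well.

Step 16
Reactants: 22 ring A C12 ketone
Product: 24 ring A enone (C12=O, C13=C14), via tris(trimethylsilyl) enol ether 23 (not isolated)
Conditions: LiN(SiMe3)2 (3.5 equiv), Me3SiCl, THF, −78 °C; then Pd(OAc)2 (10 mol%), O2 (1 atm), DMSO, 25 °C; 1 M HCl work-up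
Reagents that add atoms: none
Why: Saegusa–Ito oxidation: kinetic deprotonation at the C13 methylene (not the hindered C11 methine) with in situ silylation, then palladation of the enol ether and β-hydride elimination from C14, gives the C13=C14 enone without enolising C11.

Step 17
Reactants: 24 ring A enone
Product: 25 12-epi allylic alcohol (12β-OH, cis to Me-20)
Conditions: i-Bu2AlH, CH2Cl2, −78 °C
Reagents that add atoms: none
Why: 1,2-Reduction of the enone: with the C10 substituent axial next to the quaternary C1, the hydride reaches C12 from the α face, trans to that axial group, so the hydroxyl should come out 12β, the epimer that the next step inverts.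

Step 18
Reactants: 25 12-epi allylic alcohol
Product: 26 12α 4-nitrobenzoate
Conditions: PPh3, DIAD, 4-nitrobenzoic acid, THF, 0 °C to rt
Reagents that add atoms: 4-nitrobenzoic acid, O=C(O)c1ccc(cc1)[N+](=O)[O-]
Why: Mitsunobu reaction inverts the allylic C12 carbinol by SN2 displacement of the oxyphosphonium ion and so sets C12 as in the target, while the neopentyl 2-OH and the tertiary 8-OH do not react.

Step 19
Reactants: 26 12α 4-nitrobenzoate
Product: 27 12α-alcohol (trans to Me-20)
Conditions: i-Bu2AlH, CH2Cl2, −78 °C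
Reagents that add atoms: none
Why: Reductive cleavage of the ester avoids the basic methanolysis that would close the chlorohydrin to the epoxide too early.

Step 20
Reactants: 27 12α-alcohol
Product: 28 12-O-triisopropylsilyl ether
Conditions: i-Pr3SiOTf (1.1 equiv), 2,6-lutidine, CH2Cl2, −78 °C
Reagents that add atoms: triisopropylsilyl triflate, CC(C)[Si](OS(=O)(=O)C(F)(F)F)(C(C)C)C(C)C
Why: Silyl ether formation at the allylic 12-OH, the least hindered of the three hydroxyls, installs a group that survives the acid of steps 21 and 32.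

Step 21
Reactants: 28 12-O-triisopropylsilyl ether
Product: 29 lactol with 7,8-O-isopropylidene group and free anomeric C6–OH
Conditions: CSA (0.2 equiv), acetone, 25 °C
Reagents that add atoms: none
Why: Acid-catalysed acetal exchange moves the isopropylidene group from O6/O7 to the cis O7/O8 diol, the thermodynamically preferred 2,3-acetonide of a lyxofuranose, and frees the anomeric hydroxyl without change at C7 or C8.

Step 22
Reactants: 29 lactol
Product: 30 γ-lactone (C6=O, ring oxygen O9)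
Conditions: TEMPO (0.2 equiv), PhI(OAc)2, CH2Cl2, 25 °C
Reagents that add atoms: none
Why: Oxoammonium (TEMPO) oxidation converts the lactol into the lactone much faster than it attacks the hindered secondary 2-OH.

Step 23
Reactants: 30 γ-lactone; 31 2-bromoprop-2-en-1-ol
Product: 34 tetraol with 2-OH, 4-OH, 6-OH (6R; 6,7-threo) and 9-OH, via lithium 2-lithioprop-2-en-1-olate 32 (not isolated), via C6 hemiketal 33 (not isolated)
Conditions: 31, t-BuLi (3 equiv), Et2O, −78 to 0 °C; then 30, THF, −78 °C; AcOH at −78 °C; then CeCl3·7H2O, NaBH4, MeOH, −40 °C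
Reagents that add atoms: none
Why: Bromine–lithium exchange gives the vinyllithium alkoxide, which adds once to the lactone because the adduct persists as the hemiketalate, and Luche reduction of the ring-opened α-methylene ketone is a 1,2-reduction under Felkin–Anh control, hydride entering anti to the C7–O bond, which should give the 6,7-threo (6R) alcohol and frees 9-OH.

Step 24
Reactants: 34 tetraol
Product: 36 C4 allylic chloride, via C4 mesylate 35 (not isolated)
Conditions: MsCl (1.1 equiv), 2,4,6-collidine, LiCl, DMF, 0 °C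
Reagents that add atoms: lithium chloride, [Li+].[Cl-]
Why: The primary allylic hydroxyl is mesylated selectively and the mesylate is displaced in situ by chloride (SN2), the three secondary hydroxyls being too hindered to react.

Step 25
Reactants: 36 C4 allylic chloride
Product: 37 6-O-triethylsilyl ether (open-chain precursor of the thiacycle)
Conditions: Et3SiCl (1.2 equiv), imidazole, CH2Cl2, −20 °C
Reagents that add atoms: chlorotriethylsilane, CC[Si](Cl)(CC)CC
Why: Silyl ether formation at the least hindered secondary hydroxyl, the allylic 6-OH, leaves 2-OH and 9-OH free, each of which sits next to a quaternary carbon.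

Step 26
Reactants: 37 6-O-triethylsilyl ether
Product: 39 eleven-membered sulfide (C3–S–C4), via epoxy thiol 38 (not isolated)
Conditions: Na2S·9H2O (1.2 equiv), EtOH/H2O 9:1, 50 °C, slow addition to 2 mM
Reagents that add atoms: sodium sulfide, [Na+].[Na+].[S-2]
Why: Double S-alkylation of sulfide: it displaces the allylic chloride, the chlorohydrin closes to the C2–C3 epoxide, and the thiolate opens it at the terminal C3 at high dilution, which closes the eleven-membered ring and returns 2-OH with its configuration retained.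

Step 27
Reactants: 39 eleven-membered sulfide
Product: 40 eleven-membered sulfone (C3–SO2–C4) with free 2-OH and 9-OH
Conditions: 30% H2O2, (NH4)6Mo7O24·4H2O (10 mol%), EtOH, 0 °C
Reagents that add atoms: hydrogen peroxide, OO
Why: Molybdate-catalysed peroxide oxidation of the sulfide to the sulfone is much faster than epoxidation of the three alkenes.

Step 28
Reactants: 40 eleven-membered sulfone
Product: 43 ten-membered (3Z),5(16)-diene with free 2-OH and 9-OH, via C4-bromo sulfone 41 (not isolated), via C3–C4 episulfone 42 (not isolated)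
Conditions: CBr2F2, KOH/Al2O3, t-BuOH/CH2Cl2, 0 to 25 °C
Reagents that add atoms: none
Why: KOH removes the allylic α-sulfonyl C4–H, the carbanion is brominated by CBr2F2, and deprotonation at C3 then displaces bromide in a 1,3-elimination to the C3–C4 episulfone, which extrudes SO2 to give the C3=C4 alkene (Ramberg–Bäcklund reaction with in situ halogenation, as used for strained cycloalkenes and conjugated dienes). The episulfone forms by 3-exo-tet closure, and its cheletropic loss of SO2 contracts the eleven-membered thiacycle to the ten-membered carbocycle. No stereocentre is created; the Z geometry follows from the cis-fused episulfone, the only one the ring can hold. The step needs halogenation at C4 and not at C3 or C16, which the combined allylic and sulfonyl activation of C4–H and the α-selectivity of sulfonyl-substituted allyl anions should secure. β-Elimination from the C3 carbanion is blocked because O2 is a potassium alkoxide, and the free 9-OH, the silyl ethers, the acetonide and the PMB ether are spectators to alumina-supported KOH at 0–25 °C.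

Step 29
Reactants: 43 ten-membered diene
Product: 44 2,9-diacetate
Conditions: Ac2O, DMAP, Et3N, CH2Cl2, 25 to 40 °C
Reagents that add atoms: acetic anhydride, CC(=O)OC(C)=O
Why: DMAP-catalysed acylation esterifies the only two free hydroxyls, the allylic 2-OH and the hindered 9-OH.

Step 30
Reactants: 44 2,9-diacetate
Product: 45 C19 primary alcohol
Conditions: DDQ, CH2Cl2/pH 7 buffer, 0 °C
Reagents that add atoms: none
Why: Oxidative cleavage of the PMB ether by DDQ (hydride abstraction, hydrolysis of the oxocarbenium ion) frees C19–OH under buffered conditions and short contact that should spare the diene.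

Step 31
Reactants: 45 C19 primary alcohol
Product: 46 C19 carboxylic acid
Conditions: TEMPO (0.3 equiv), PhI(OAc)2 (2.5 equiv), MeCN/H2O 1:1, 25 °C
Reagents that add atoms: water, O
Why: Oxoammonium oxidation of the primary alcohol through the aldehyde hydrate gives the acid under near-neutral conditions that do not epimerise C17.

Step 32
Reactants: 46 C19 carboxylic acid
Product: 47 γ-lactone with free 6R-OH and 8-OH and 12-O-triisopropylsilyl ether
Conditions: AcOH/THF/H2O 3:1:1, 45 °C
Reagents that add atoms: none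
Why: Acid hydrolysis removes the acetonide and the secondary triethylsilyl ether, and the freed 7-OH lactonises with the C19 acid (five-membered ring preferred over the six-membered one at 6-OH) while the triisopropylsilyl ether and the acetates stay.

Step 33
Reactants: 47 hydroxy lactone
Product: 48 12-O-triisopropylsilyl ether of the target (6S chloride)
Conditions: PPh3, hexachloroacetone, CH2Cl2, −20 to 0 °C
Reagents that add atoms: hexachloroacetone, ClC(Cl)(Cl)C(=O)C(Cl)(Cl)Cl
Why: Appel-type chlorination: the alkoxyphosphonium ion of the allylic 6R-alcohol is displaced by chloride in an SN2 step with inversion, under conditions known to suppress allylic transposition, which sets 6S, and the tertiary 8-OH is inert.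

Step 34
Reactants: 48 12-O-triisopropylsilyl ether of the target
Product: 49 CNP0253247.1
Conditions: HF·pyridine, THF, 25 °C
Reagents that add atoms: none
Why: Fluoride-mediated desilylation under non-basic conditions frees 12-OH without touching the allylic chloride, the acetates or the β-hydroxy lactone.

Compound list
1 | L-arabinose | O=C[C@H](O)[C@@H](O)[C@@H](O)CO | starting material
2 | 5-O-(tert-butyldiphenylsilyl)-L-arabinofuranose (anomeric mixture) | CC(C)(C)[Si](c1ccccc1)(c1ccccc1)OC[C@@H]1OC(O)[C@H](O)[C@H]1O | intermediate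
3 | 5-O-TBDPS-1,2-O-isopropylidene-β-L-arabinofuranose | CC(C)(C)[Si](c1ccccc1)(c1ccccc1)OC[C@@H]1O[C@@H]2OC(C)(C)O[C@@H]2[C@H]1O | intermediate
4 | 5-O-TBDPS-1,2-O-isopropylidene-β-L-threo-pentofuranos-3-ulose | CC(C)(C)[Si](c1ccccc1)(c1ccccc1)OC[C@@H]1O[C@@H]2OC(C)(C)O[C@@H]2C1=O | intermediate
5 | isopropenylmagnesium bromide (prop-1-en-2-ylmagnesium bromide) | C=C(C)[Mg]Br | starting material
6 | 5-O-TBDPS-1,2-O-isopropylidene-3-C-(prop-1-en-2-yl)-β-L-lyxofuranose (tertiary 3-OH cis to O2) | CC(C)(C)[Si](c1ccccc1)(c1ccccc1)OC[C@@H]1O[C@@H]2OC(C)(C)O[C@@H]2[C@@]1(O)C(=C)C | intermediate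
7 | 5-O-TBDPS-3-C-(3-hydroxyprop-1-en-2-yl)-1,2-O-isopropylidene-β-L-lyxofuranose (tertiary 3-OH cis to O2) | CC(C)(C)[Si](c1ccccc1)(c1ccccc1)OC[C@@H]1O[C@@H]2OC(C)(C)O[C@@H]2[C@@]1(O)C(=C)CO | intermediate
8 | 5-O-TBDPS-3-C-[(2S)-1-hydroxypropan-2-yl]-1,2-O-isopropylidene-β-L-lyxofuranose | CC(C)(C)[Si](c1ccccc1)(c1ccccc1)OC[C@@H]1O[C@@H]2OC(C)(C)O[C@@H]2[C@@]1(O)[C@@H](C)CO | intermediate
9 | 5-O-TBDPS-3-C-[(2S)-1-(4-methoxybenzyloxy)propan-2-yl]-1,2-O-isopropylidene-β-L-lyxofuranose | CC(C)(C)[Si](c1ccccc1)(c1ccccc1)OC[C@@H]1O[C@@H]2OC(C)(C)O[C@@H]2[C@@]1(O)[C@@H](C)COCc1ccc(OC)cc1 | intermediate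
10 | 3-C-[(2S)-1-(4-methoxybenzyloxy)propan-2-yl]-1,2-O-isopropylidene-β-L-lyxofuranose | OC[C@@H]1O[C@@H]2OC(C)(C)O[C@@H]2[C@@]1(O)[C@@H](C)COCc1ccc(OC)cc1 | intermediate
11 | 3-C-[(2S)-1-(4-methoxybenzyloxy)propan-2-yl]-1,2-O-isopropylidene-β-L-lyxo-pentodialdo-1,4-furanose (C10 aldehyde) | O=C[C@@H]1O[C@@H]2OC(C)(C)O[C@@H]2[C@@]1(O)[C@@H](C)COCc1ccc(OC)cc1 | intermediate
12 | 3-(triphenyl-λ5-phosphanylidene)butan-2-one | CC(=O)C(C)=P(c1ccccc1)(c1ccccc1)c1ccccc1 | starting material
13 | (E)-enone: furanose of 11 carrying CH=C(CH3)C(=O)CH3 at C9 (C10=C11, Me-20, C12=O, C13) | CC(=O)/C(C)=C/[C@@H]1O[C@@H]2OC(C)(C)O[C@@H]2[C@@]1(O)[C@@H](C)COCc1ccc(OC)cc1 | intermediate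
14 | 2-silyloxy diene: C9–CH=C(CH3)–C(OSiEt3)=CH2 (E at C10=C11) with 8-O-SiEt3 | C=C(O[Si](CC)(CC)CC)/C(C)=C/[C@@H]1O[C@@H]2OC(C)(C)O[C@@H]2[C@@]1(O[Si](CC)(CC)CC)[C@@H](C)COCc1ccc(OC)cc1 | intermediate
15 | methacrolein (2-methylprop-2-enal) | C=C(C)C=O | starting material
16 | Diels–Alder adduct: ring A with C1 (Me-15, CHO) and C10 as in the target, C11=C12 triethylsilyl enol ether, furanose (1,2-acetonide, 8-O-SiEt3, C19 OPMB) at C10 | O=C[C@@]1(C)CCC(O[Si](CC)(CC)CC)=C(C)[C@@H]1[C@@H]2O[C@@H]3OC(C)(C)O[C@@H]3[C@@]2(O[Si](CC)(CC)CC)[C@@H](C)COCc4ccc(OC)cc4 | intermediate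
17 | chloroiodomethane | ClCI | starting material
18 | chloromethyllithium | [Li]CCl | intermediate
19 | C2-epimeric chlorohydrins of 16 (C2–OH, C3–Cl) | ClCC(O)[C@@]1(C)CCC(O[Si](CC)(CC)CC)=C(C)[C@@H]1[C@@H]2O[C@@H]3OC(C)(C)O[C@@H]3[C@@]2(O[Si](CC)(CC)CC)[C@@H](C)COCc4ccc(OC)cc4 | intermediate
20 | chloromethyl ketone (C2=O, C3–Cl) | ClCC(=O)[C@@]1(C)CCC(O[Si](CC)(CC)CC)=C(C)[C@@H]1[C@@H]2O[C@@H]3OC(C)(C)O[C@@H]3[C@@]2(O[Si](CC)(CC)CC)[C@@H](C)COCc4ccc(OC)cc4 | intermediate
21 | (2R)-chlorohydrin with C11=C12 silyl enol ether and 8-O-SiEt3 | ClC[C@H](O)[C@@]1(C)CCC(O[Si](CC)(CC)CC)=C(C)[C@@H]1[C@@H]2O[C@@H]3OC(C)(C)O[C@@H]3[C@@]2(O[Si](CC)(CC)CC)[C@@H](C)COCc4ccc(OC)cc4 | intermediate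
22 | ring A C12 ketone, Me-20 cis to C9, free 2-OH and 8-OH | ClC[C@H](O)[C@@]1(C)CCC(=O)[C@H](C)[C@@H]1[C@@H]2O[C@@H]3OC(C)(C)O[C@@H]3[C@@]2(O)[C@@H](C)COCc4ccc(OC)cc4 | intermediate
23 | tris(trimethylsilyl) derivative: C12=C13 silyl enol ether, 2-O-SiMe3, 8-O-SiMe3 | ClC[C@H](O[Si](C)(C)C)[C@@]1(C)CC=C(O[Si](C)(C)C)[C@H](C)[C@@H]1[C@@H]2O[C@@H]3OC(C)(C)O[C@@H]3[C@@]2(O[Si](C)(C)C)[C@@H](C)COCc4ccc(OC)cc4 | intermediate
24 | ring A enone (C12=O, C13=C14) | ClC[C@H](O)[C@@]1(C)C=CC(=O)[C@H](C)[C@@H]1[C@@H]2O[C@@H]3OC(C)(C)O[C@@H]3[C@@]2(O)[C@@H](C)COCc4ccc(OC)cc4 | intermediate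
25 | 12-epi allylic alcohol (12β-OH cis to Me-20) | ClC[C@H](O)[C@@]1(C)C=C[C@H](O)[C@H](C)[C@@H]1[C@@H]2O[C@@H]3OC(C)(C)O[C@@H]3[C@@]2(O)[C@@H](C)COCc4ccc(OC)cc4 | intermediate
26 | 12α 4-nitrobenzoate | ClC[C@H](O)[C@@]1(C)C=C[C@@H](OC(=O)c5ccc(cc5)[N+](=O)[O-])[C@H](C)[C@@H]1[C@@H]2O[C@@H]3OC(C)(C)O[C@@H]3[C@@]2(O)[C@@H](C)COCc4ccc(OC)cc4 | intermediate
27 | 12α-alcohol (trans to Me-20, as in the target) | ClC[C@H](O)[C@@]1(C)C=C[C@@H](O)[C@H](C)[C@@H]1[C@@H]2O[C@@H]3OC(C)(C)O[C@@H]3[C@@]2(O)[C@@H](C)COCc4ccc(OC)cc4 | intermediate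
28 | 12-O-triisopropylsilyl ether, furanose 1,2-acetonide, free 2-OH and 8-OH | ClC[C@H](O)[C@@]1(C)C=C[C@@H](O[Si](C(C)C)(C(C)C)C(C)C)[C@H](C)[C@@H]1[C@@H]2O[C@@H]3OC(C)(C)O[C@@H]3[C@@]2(O)[C@@H](C)COCc4ccc(OC)cc4 | intermediate
29 | lactol: 7,8-O-isopropylidene, free anomeric C6–OH | ClC[C@H](O)[C@@]1(C)C=C[C@@H](O[Si](C(C)C)(C(C)C)C(C)C)[C@H](C)[C@@H]1[C@@H]2OC(O)[C@@H]3OC(C)(C)O[C@]23[C@@H](C)COCc4ccc(OC)cc4 | intermediate
30 | γ-lactone (C6=O, O9), 7,8-O-isopropylidene | ClC[C@H](O)[C@@]1(C)C=C[C@@H](O[Si](C(C)C)(C(C)C)C(C)C)[C@H](C)[C@@H]1[C@@H]2OC(=O)[C@@H]3OC(C)(C)O[C@]23[C@@H](C)COCc4ccc(OC)cc4 | intermediate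
31 | 2-bromoprop-2-en-1-ol | C=C(Br)CO | starting material
32 | lithium 2-lithioprop-2-en-1-olate | [Li]C(=C)CO[Li] | intermediate
33 | C6 hemiketal bearing the 3-hydroxyprop-1-en-2-yl group (C5=C16, C4–OH) | ClC[C@H](O)[C@@]1(C)C=C[C@@H](O[Si](C(C)C)(C(C)C)C(C)C)[C@H](C)[C@@H]1[C@@H]2OC(O)(C(=C)CO)[C@@H]3OC(C)(C)O[C@]23[C@@H](C)COCc4ccc(OC)cc4 | intermediate
34 | tetraol: 2-OH, 4-OH, 6R-OH (6,7-threo), 9-OH; 3-Cl; 7,8-acetonide; 12-O-TIPS; C19 OPMB | ClC[C@H](O)[C@@]1(C)C=C[C@@H](O[Si](C(C)C)(C(C)C)C(C)C)[C@H](C)[C@@H]1[C@H](O)[C@]2(OC(C)(C)O[C@H]2[C@H](O)C(=C)CO)[C@@H](C)COCc3ccc(OC)cc3 | intermediate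
35 | C4 methanesulfonate of 34 | ClC[C@H](O)[C@@]1(C)C=C[C@@H](O[Si](C(C)C)(C(C)C)C(C)C)[C@H](C)[C@@H]1[C@H](O)[C@]2(OC(C)(C)O[C@H]2[C@H](O)C(=C)COS(C)(=O)=O)[C@@H](C)COCc3ccc(OC)cc3 | intermediate
36 | C4 allylic chloride (3,4-dichloride, free 2-OH, 6-OH, 9-OH) | ClC[C@H](O)[C@@]1(C)C=C[C@@H](O[Si](C(C)C)(C(C)C)C(C)C)[C@H](C)[C@@H]1[C@H](O)[C@]2(OC(C)(C)O[C@H]2[C@H](O)C(=C)CCl)[C@@H](C)COCc3ccc(OC)cc3 | intermediate
37 | 6-O-triethylsilyl ether of 36 | ClC[C@H](O)[C@@]1(C)C=C[C@@H](O[Si](C(C)C)(C(C)C)C(C)C)[C@H](C)[C@@H]1[C@H](O)[C@]2(OC(C)(C)O[C@H]2[C@H](O[Si](CC)(CC)CC)C(=C)CCl)[C@@H](C)COCc3ccc(OC)cc3 | intermediate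
38 | C2–C3 epoxide with C4 thiol | C1O[C@@H]1[C@@]2(C)C=C[C@@H](O[Si](C(C)C)(C(C)C)C(C)C)[C@H](C)[C@@H]2[C@H](O)[C@]2(OC(C)(C)O[C@H]2[C@H](O[Si](CC)(CC)CC)C(=C)CS)[C@@H](C)COCc3ccc(OC)cc3 | intermediate
39 | eleven-membered sulfide (C3–S–C4), free 2-OH and 9-OH | C=C1CSC[C@H](O)[C@@]2(C)C=C[C@@H](O[Si](C(C)C)(C(C)C)C(C)C)[C@H](C)[C@@H]2[C@H](O)[C@]2(OC(C)(C)O[C@H]2[C@@H]1O[Si](CC)(CC)CC)[C@@H](C)COCc3ccc(OC)cc3 | intermediate
40 | eleven-membered sulfone (C3–SO2–C4), free 2-OH and 9-OH, 6-O-TES, 7,8-acetonide, 12-O-TIPS, C19 OPMB | C=C1CS(=O)(=O)C[C@H](O)[C@@]2(C)C=C[C@@H](O[Si](C(C)C)(C(C)C)C(C)C)[C@H](C)[C@@H]2[C@H](O)[C@]2(OC(C)(C)O[C@H]2[C@@H]1O[Si](CC)(CC)CC)[C@@H](C)COCc3ccc(OC)cc3 | intermediate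
41 | C4-bromo sulfone | C=C1C(Br)S(=O)(=O)C[C@H](O)[C@@]2(C)C=C[C@@H](O[Si](C(C)C)(C(C)C)C(C)C)[C@H](C)[C@@H]2[C@H](O)[C@]2(OC(C)(C)O[C@H]2[C@@H]1O[Si](CC)(CC)CC)[C@@H](C)COCc3ccc(OC)cc3 | intermediate
42 | C3–C4 episulfone (cis-fused thiirane 1,1-dioxide) | C=C1C3C(S3(=O)=O)[C@H](O)[C@@]2(C)C=C[C@@H](O[Si](C(C)C)(C(C)C)C(C)C)[C@H](C)[C@@H]2[C@H](O)[C@]2(OC(C)(C)O[C@H]2[C@@H]1O[Si](CC)(CC)CC)[C@@H](C)COCc3ccc(OC)cc3 | intermediate
43 | ten-membered (3Z),5(16)-diene, free 2-OH and 9-OH, 6-O-TES, 7,8-acetonide, 12-O-TIPS, C19 OPMB | C=C1/C=C\[C@H](O)[C@@]2(C)C=C[C@@H](O[Si](C(C)C)(C(C)C)C(C)C)[C@H](C)[C@@H]2[C@H](O)[C@]2(OC(C)(C)O[C@H]2[C@@H]1O[Si](CC)(CC)CC)[C@@H](C)COCc3ccc(OC)cc3 | intermediate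
44 | 2,9-diacetate of 43 | C=C1/C=C\[C@H](OC(C)=O)[C@@]2(C)C=C[C@@H](O[Si](C(C)C)(C(C)C)C(C)C)[C@H](C)[C@@H]2[C@H](OC(C)=O)[C@]2(OC(C)(C)O[C@H]2[C@@H]1O[Si](CC)(CC)CC)[C@@H](C)COCc3ccc(OC)cc3 | intermediate
45 | C19 primary alcohol | C=C1/C=C\[C@H](OC(C)=O)[C@@]2(C)C=C[C@@H](O[Si](C(C)C)(C(C)C)C(C)C)[C@H](C)[C@@H]2[C@H](OC(C)=O)[C@]2(OC(C)(C)O[C@H]2[C@@H]1O[Si](CC)(CC)CC)[C@@H](C)CO | intermediate
46 | C19 carboxylic acid | C=C1/C=C\[C@H](OC(C)=O)[C@@]2(C)C=C[C@@H](O[Si](C(C)C)(C(C)C)C(C)C)[C@H](C)[C@@H]2[C@H](OC(C)=O)[C@]2(OC(C)(C)O[C@H]2[C@@H]1O[Si](CC)(CC)CC)[C@@H](C)C(=O)O | intermediate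
47 | γ-lactone (C19 to O7) with 6R-OH, 8-OH and 12-O-TIPS | C=C1/C=C\[C@H](OC(C)=O)[C@@]2(C)C=C[C@@H](O[Si](C(C)C)(C(C)C)C(C)C)[C@H](C)[C@@H]2[C@H](OC(C)=O)[C@]2(O)[C@@H](C)C(=O)O[C@H]2[C@@H]1O | intermediate
48 | 12-O-triisopropylsilyl ether of the target (6S chloride) | C=C1/C=C\[C@H](OC(C)=O)[C@@]2(C)C=C[C@@H](O[Si](C(C)C)(C(C)C)C(C)C)[C@H](C)[C@@H]2[C@H](OC(C)=O)[C@]2(O)[C@@H](C)C(=O)O[C@H]2[C@H]1Cl | intermediate
49 | CNP0253247.1 (1S,2S,6S,7R,8R,9S,10S,11R,12R,17R) | C=C1/C=C\[C@H](OC(C)=O)[C@@]2(C)C=C[C@@H](O)[C@H](C)[C@@H]2[C@H](OC(C)=O)[C@]2(O)[C@@H](C)C(=O)O[C@H]2[C@H]1Cl | target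

Total step count: 34 steps. Longest linear sequence: 34 steps (1 to 49); compounds 5, 12, 15, 17 and 31 are commercial.

Steps most likely to fail

Step 28. Over-bromination at the doubly activated C4, or hydroxide-induced retro-aldol opening of the β-hydroxy sulfone, may outrun the 1,3-elimination. The fallback sets out from sulfone 40 and separates halogenation from elimination: 40 is treated with LiN(SiMe3)2 (3.2 equiv, THF, −78 °C; the 2,9-dialkoxide C4 carbanion) and C2Cl6 to give the C4-chloro sulfone F1, which is isolated. KOt-Bu in THF at −40 to 0 °C should then bring about the same episulfone collapse and return the route at diene 43.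

Step 26. Intermolecular S-alkylation (oligomerisation) may outrun ring closure, and the C6 silyl ether may be lost in the basic aqueous medium. The fallback sets out from 37 and makes the two C–S bonds one at a time: KSAc in DMF at 0 °C displaces only the allylic chloride to give the C4 thioacetate F2. K2CO3 in degassed MeOH at high dilution then removes the acetyl group, closes the chlorohydrin to the C2–C3 epoxide and lets the thiolate open it at C3 in a unimolecular step, which returns the route at sulfide 39.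

Step 12. The Lewis acid may desilylate the dienol ether (Mukaiyama-type addition), or the exo preference of the formyl group may be too low to fix C1. The fallback sets out from diene 14, which is heated with methacrylonitrile (toluene, 110 °C, sealed tube); the small linear nitrile leaves the methyl group in the endo position and gives the nitrile adduct F3. Reduction with i-Bu2AlH at −78 °C gives, on aqueous quench, the aldimine F4, whose buffered hydrolysis returns the route at aldehyde 16.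

Further compounds
F1 | step 28 | C4-chloro sulfone | C=C1C(Cl)S(=O)(=O)C[C@H](O)[C@@]2(C)C=C[C@@H](O[Si](C(C)C)(C(C)C)C(C)C)[C@H](C)[C@@H]2[C@H](O)[C@]2(OC(C)(C)O[C@H]2[C@@H]1O[Si](CC)(CC)CC)[C@@H](C)COCc3ccc(OC)cc3
F2 | step 26 | C4 thioacetate | ClC[C@H](O)[C@@]1(C)C=C[C@@H](O[Si](C(C)C)(C(C)C)C(C)C)[C@H](C)[C@@H]1[C@H](O)[C@]2(OC(C)(C)O[C@H]2[C@H](O[Si](CC)(CC)CC)C(=C)CSC(C)=O)[C@@H](C)COCc3ccc(OC)cc3
F3 | step 12 | nitrile adduct (C2 as nitrile) | N#C[C@@]1(C)CCC(O[Si](CC)(CC)CC)=C(C)[C@@H]1[C@@H]2O[C@@H]3OC(C)(C)O[C@@H]3[C@@]2(O[Si](CC)(CC)CC)[C@@H](C)COCc4ccc(OC)cc4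
F4 | step 12 | aldimine (C2 as CH=NH) | N=C[C@@]1(C)CCC(O[Si](CC)(CC)CC)=C(C)[C@@H]1[C@@H]2O[C@@H]3OC(C)(C)O[C@@H]3[C@@]2(O[Si](CC)(CC)CC)[C@@H](C)COCc4ccc(OC)cc4
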